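**Plan**

- Retrosynthesis: the carbinol is taken back to a ketone, and the ring-B CH2 next to ring C to a temporary ketone that serves as handle for epimerization and olefin shift. Ring B is then cut at two bonds, carbonyl carbon to quaternary carbon of ring C and ring-C methine to ring-B CH2. This gives a ring C/D alkenyllithium and a ring-A-fused 2-methyl-2-vinylcyclobutanone.
- Enabling feature: with its olefin moved one position, between the methyl-bearing carbon and the adjacent CH, ring B is a cyclooct-4-enone, the retron of an oxy-Cope ring expansion. The temporary four-membered ring joins the carbinol carbon to the methyl-bearing olefinic carbon.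
- Forward: ring D to ring C by asymmetric Robinson annulation, reductive triflation and stannylation; ring A plus cyclobutanone by keteniminium [2+2] and α-vinylation; union and ring B by addition/oxy-Cope/methylation; then allylic oxidation, base-mediated epimerization and olefin shift, deoxygenation, ketone reduction.
- Stereochemistry: ring-A methyl from (S)-citronellic acid; ring C/D quaternary centre from the chiral-imine Michael addition; trans fusion from Li/NH3. The cyclobutane, set anti to the ring-A methyl, fixes the face of the sigmatropic step, and methylation anti to the new bond sets the second quaternary carbon.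
- The ring-B/C methine is then corrected thermodynamically, the ring-A/B methine by kinetic protonation, and the carbinol by dissolving-metal reduction.

Key step: step 11

Remark: in step 9 the tether methyl is assumed to take the convex (exo) position; ketone 21 is carried as a mixture of epimers at the methyl-bearing cyclobutanone carbon, which converge in enolate 22.

**Route**

Step 1
Reactants: 1 3,3-dimethylcyclohexan-1-one
Product: 3 2,5,5-trimethylcyclohexan-1-one (racemic), via lithium enolate 2 (not isolated)
Conditions: LiN(i-Pr)2, THF, −78 °C; MeI, −78 → 0 °C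
Reagents that add atoms: iodomethane, CI
Why: Kinetic deprotonation should occur at the CH2 remote from the gem-dimethyl group and the enolate is C-methylated (enolate alkylation); the new centre is racemic and is reset in step 2.

Step 2
Reactants: 3 2,5,5-trimethylcyclohexan-1-one; 4 (R)-1-phenylethan-1-amine; 5 but-3-en-2-one
Product: 8 (S)-2,5,5-trimethyl-2-(3-oxobutyl)cyclohexan-1-one, via imine 6 (not isolated), via Michael-adduct imine 7 (not isolated)
Conditions: 4, TsOH (cat.), toluene, reflux, water separator; 5, THF, 25 °C; AcOH, H2O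
Reagents that add atoms: water, O
Why: The secondary enamine tautomer of the chiral imine adds to the enone at the more substituted carbon (deracemizing Michael addition, first half of an asymmetric Robinson annulation), the (R)-auxiliary shielding one face so that the quaternary centre should form as (S); hydrolysis returns the auxiliary.

Step 3
Reactants: 8 (S)-2,5,5-trimethyl-2-(3-oxobutyl)cyclohexan-1-one
Product: 9 (S)-4a,7,7-trimethyl-4,4a,5,6,7,8-hexahydronaphthalen-2(3H)-one
Conditions: KOH, MeOH, 65 °C
Reagents that add atoms: none
Why: Intramolecular aldol condensation (second half of the Robinson annulation) closes ring C as the conjugated enone without forming a stereocentre.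

Step 4
Reactants: 9 (S)-4a,7,7-trimethyl-4,4a,5,6,7,8-hexahydronaphthalen-2(3H)-one
Product: 11 (4aS,8aS)-4a,7,7-trimethyl-3,4,4a,5,6,7,8,8a-octahydronaphthalen-2-yl trifluoromethanesulfonate, via lithium enolate 10 (not isolated)
Conditions: Li, NH3(l), THF, t-BuOH (1 equiv), −78 °C; NH3 removed; PhNTf2, THF, 0 °C
Reagents that add atoms: N-phenylbis(trifluoromethanesulfonimide), O=S(=O)(N(c1ccccc1)S(=O)(=O)C(F)(F)F)C(F)(F)F
Why: Dissolving-metal reduction of the enone protonates the β-carbon axially to give the trans-fused enolate regiospecifically, and O-sulfonylation fixes that regiochemistry as the enol triflate (reductive triflation).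

Step 5
Reactants: 11 (4aS,8aS)-4a,7,7-trimethyl-3,4,4a,5,6,7,8,8a-octahydronaphthalen-2-yl trifluoromethanesulfonate
Product: 12 trimethyl[(4aS,8aS)-4a,7,7-trimethyl-3,4,4a,5,6,7,8,8a-octahydronaphthalen-2-yl]stannane
Conditions: Me3SnSnMe3, Pd(PPh3)4 (cat.), LiCl, THF, 65 °C
Reagents that add atoms: hexamethylditin, C[Sn](C)(C)[Sn](C)(C)C
Why: Palladium-catalysed coupling of the enol triflate with the distannane (Stille-type stannylation) replaces OTf by SnMe3 without moving the double bond or touching a stereocentre.

Step 6
Reactants: 13 (S)-3,7-dimethyloct-6-enoic acid; 14 pyrrolidine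
Product: 15 (S)-3,7-dimethyl-1-(pyrrolidin-1-yl)oct-6-en-1-one
Conditions: EDC·HCl, DMAP (cat.), CH2Cl2, 0 → 25 °C
Reagents that add atoms: none
Why: Carbodiimide amide coupling gives the tertiary amide needed for keteniminium formation; the stereocentre is not involved.

Step 7
Reactants: 15 (S)-3,7-dimethyl-1-(pyrrolidin-1-yl)oct-6-en-1-one
Product: 17 (S)-4-methyl-6-oxo-6-(pyrrolidin-1-yl)hexanal, via ozonide 16 (not isolated)
Conditions: O3, CH2Cl2, −78 °C; Me2S, −78 → 25 °C
Reagents that add atoms: ozone, [O-][O+]=O
Why: Ozonolysis with reductive work-up cleaves the only olefin to the aldehyde and leaves amide and stereocentre untouched.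

Step 8
Reactants: 17 (S)-4-methyl-6-oxo-6-(pyrrolidin-1-yl)hexanal
Product: 18 (S,Z)-3-methyl-1-(pyrrolidin-1-yl)oct-6-en-1-one
Conditions: EtPPh3Br, NaN(SiMe3)2, THF, −78 → 25 °C
Reagents that add atoms: ethyltriphenylphosphonium bromide, CC[P+](c1ccccc1)(c1ccccc1)c1ccccc1.[Br-]
Why: Wittig olefination with the unstabilized ylide should give the cis-disubstituted olefin, whose geometry is of no later consequence because that carbon is enolized in step 10.

Step 9
Reactants: 18 (S,Z)-3-methyl-1-(pyrrolidin-1-yl)oct-6-en-1-one
Product: 21 cis-fused (4S)-4,7-dimethylbicyclo[3.2.0]heptan-6-one (4-methyl exo; epimers at carbon 7), via keteniminium triflate 19 (not isolated), via cyclobutaniminium triflate 20 (not isolated)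
Conditions: Tf2O, 2,4,6-collidine, ClCH2CH2Cl, 80 °C; aq. NaHCO3, 25 °C
Reagents that add atoms: water, O
Why: Amide activation gives a keteniminium ion that undergoes intramolecular [2+2] cycloaddition with the tethered olefin; the three-atom tether enforces the bicyclo[3.2.0] regiochemistry and cis fusion, and the adjacent methyl stereocentre should direct ring formation so that the methyl ends up exo (trans to the four-membered ring); hydrolysis gives the cyclobutanone.

Step 10
Reactants: 21 cis-fused (4S)-4,7-dimethylbicyclo[3.2.0]heptan-6-one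
Product: 23 cis-fused (4S)-4,7-dimethyl-7-vinylbicyclo[3.2.0]heptan-6-one (4-methyl exo; 7-vinyl exo; 7-methyl endo), via lithium enolate 22 (not isolated)
Conditions: LiN(SiMe3)2, toluene, 0 °C; CH2=CHBr, Pd2(dba)3 (cat.), P(t-Bu)3 (cat.), 25 °C
Reagents that add atoms: vinyl bromide, C=CBr
Why: Palladium-catalysed α-alkenylation of the ketone enolate; only the non-bridgehead α-carbon can enolize, and the vinyl group should be delivered from the convex face, giving the quaternary centre with exo vinyl.

Step 11
Reactants: 12 trimethyl[(4aS,8aS)-4a,7,7-trimethyl-3,4,4a,5,6,7,8,8a-octahydronaphthalen-2-yl]stannane; 23 cis-fused (4S)-4,7-dimethyl-7-vinylbicyclo[3.2.0]heptan-6-one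
Product: 27 tetracyclic ring-B ketone (ketone at the future carbinol carbon; ring-B olefin between the methyl-bearing carbon and the CH toward ring C; quaternary methyl as in the target; ring-B/C methine and ring-A/B methine epimeric to the target), via alkenyllithium 24 (not isolated), via cyclobutanolate 25 (not isolated), via ring-expanded enolate 26 (not isolated)
Conditions: 12, MeLi, THF, −78 → −20 °C; 23, −78 °C; HMPA, −78 → 25 °C; MeI, 0 °C
Reagents that add atoms: iodomethane, CI
Why: Tin–lithium exchange gives the alkenyllithium, which adds to the cyclobutanone from the convex face, cis to the exo vinyl group; the cis-1,2-dialkenylcyclobutanolate then undergoes a strain-driven anionic oxy-Cope ([3,3]) shift through the only attainable boat array, breaking the cyclobutane bond between carbinol carbon and vinyl-bearing carbon while the ring-C olefinic CH bonds to the vinyl CH2, and the regiodefined enolate is C-methylated in the same flask. The closest known reaction type is the cyclooctenone synthesis by oxy-Cope rearrangement of 1,2-dialkenylcyclobutanols combined with enolate alkylation. Ring B is closed by four-atom ring expansion of the temporary four-membered ring, not end to end, so the usual medium-ring penalty should not apply. The ring-B/C methine is fixed by the boat geometry, hence by the cyclobutane configuration set in step 9, which delivers the vinyl terminus to the ring-C face syn to the angular methyl; the quaternary carbon is fixed by methylation anti to this new axial bond, which should place the methyl axial on the face it occupies in the target. The step needs exo addition, a cis relationship of the two alkenyl groups, a concerted shift faster than alkoxide fragmentation, and C- over O-methylation; the cup shape of the bicyclic ketone, the exo vinyl group, ring strain, and MeI in THF/HMPA should secure these.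

Step 12
Reactants: 27 tetracyclic ring-B ketone
Product: 28 tetracyclic ene-dione (new ketone at the ring-B CH2 between the olefin and ring C; conjugated β-methyl enone)
Conditions: Rh2(cap)4 (cat.; cap = caprolactamate), t-BuOOH, K2CO3, CH2Cl2, 25 °C
Reagents that add atoms: tert-butyl hydroperoxide, CC(C)(C)OO
Why: Rhodium-catalysed allylic C–H oxidation should convert the allylic CH2 next to the less substituted olefin carbon into the enone carbonyl, the usual site for 1-methylcycloalkenes.

Step 13
Reactants: 28 tetracyclic ene-dione
Product: 30 tetracyclic dione with the tetrasubstituted ring-A/B olefin and all stereocentres as in the target, via dipotassium bis-enolate 29 (not isolated)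
Conditions: KOt-Bu (5 equiv), THF, 0 → 25 °C; inverse quench into AcOH, THF, −78 °C
Reagents that add atoms: none
Why: Excess base converts both ketones into enolates (the enone through γ-deprotonation to the extended dienolate), the methine next to the temporary ketone equilibrates so that the ring-B bond becomes equatorial on ring C (trans fusion, relief of the 1,3-diaxial contact with the angular methyl), and kinetic α-protonation of the bis-enolate gives the deconjugated tetrasubstituted olefin (deconjugative protonation) and sets the ring-A/B methine anti to the adjacent methyl.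

Step 14
Reactants: 30 tetracyclic dione
Product: 32 tetracyclic ketone (oxo analogue of the target), via tosylhydrazone 31 (not isolated)
Conditions: TsNHNH2, EtOH, 25 °C; catecholborane, CHCl3, 0 °C; NaOAc·3H2O, 60 °C
Reagents that add atoms: none
Why: Only the less hindered ketone should form the tosylhydrazone, and hydride delivery with loss of N2 and sulfinate (Caglioti-type reduction) gives the CH2 group without moving the non-conjugated olefin.

Step 15
Reactants: 32 tetracyclic ketone
Product: 33 target alcohol
Conditions: Li, NH3(l), THF, EtOH, −78 °C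
Reagents that add atoms: none
Why: Dissolving-metal reduction of the hindered ketone should give the thermodynamically preferred alcohol, with the hydroxyl on the face anti to the neighbouring quaternary methyl and the ring-A methyl, as in the target.

**Compound list**

1 | 3,3-dimethylcyclohexan-1-one | CC1(C)CCCC(=O)C1 | starting material
2 | lithium 5,5-dimethylcyclohex-1-en-1-olate | [Li]OC1=CCCC(C)(C)C1 | intermediate
3 | 2,5,5-trimethylcyclohexan-1-one (racemic) | CC1CCC(C)(C)CC1=O | intermediate
4 | (R)-1-phenylethan-1-amine | C[C@@H](N)c1ccccc1 | starting material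
5 | but-3-en-2-one | CC(=O)C=C | starting material
6 | (R)-N-(2,5,5-trimethylcyclohexylidene)-1-phenylethan-1-amine | CC1CCC(C)(C)CC1=N[C@H](C)c1ccccc1 | intermediate
7 | (R)-N-[(S)-2,5,5-trimethyl-2-(3-oxobutyl)cyclohexylidene]-1-phenylethan-1-amine | CC(=O)CC[C@]1(C)CCC(C)(C)CC1=N[C@H](C)c1ccccc1 | intermediate
8 | (S)-2,5,5-trimethyl-2-(3-oxobutyl)cyclohexan-1-one | CC(=O)CC[C@]1(C)CCC(C)(C)CC1=O | intermediate
9 | (S)-4a,7,7-trimethyl-4,4a,5,6,7,8-hexahydronaphthalen-2(3H)-one | O=C1CC[C@]2(C)CCC(C)(C)CC2=C1 | intermediate
10 | lithium (4aS,8aS)-4a,7,7-trimethyl-3,4,4a,5,6,7,8,8a-octahydronaphthalen-2-olate (trans-fused) | [Li]OC1=C[C@@H]2CC(C)(C)CC[C@@]2(C)CC1 | intermediate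
11 | (4aS,8aS)-4a,7,7-trimethyl-3,4,4a,5,6,7,8,8a-octahydronaphthalen-2-yl trifluoromethanesulfonate | FC(F)(F)S(=O)(=O)OC1=C[C@@H]2CC(C)(C)CC[C@@]2(C)CC1 | intermediate
12 | trimethyl[(4aS,8aS)-4a,7,7-trimethyl-3,4,4a,5,6,7,8,8a-octahydronaphthalen-2-yl]stannane | C[Sn](C)(C)C1=C[C@@H]2CC(C)(C)CC[C@@]2(C)CC1 | intermediate
13 | (S)-3,7-dimethyloct-6-enoic acid ((S)-citronellic acid) | C[C@@H](CCC=C(C)C)CC(=O)O | starting material
14 | pyrrolidine | C1CCNC1 | starting material
15 | (S)-3,7-dimethyl-1-(pyrrolidin-1-yl)oct-6-en-1-one | C[C@@H](CCC=C(C)C)CC(=O)N1CCCC1 | intermediate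
16 | (3S)-5-(5,5-dimethyl-1,2,4-trioxolan-3-yl)-3-methyl-1-(pyrrolidin-1-yl)pentan-1-one (ozonide) | C[C@@H](CCC1OOC(C)(C)O1)CC(=O)N1CCCC1 | intermediate
17 | (S)-4-methyl-6-oxo-6-(pyrrolidin-1-yl)hexanal | C[C@@H](CCC=O)CC(=O)N1CCCC1 | intermediate
18 | (S,Z)-3-methyl-1-(pyrrolidin-1-yl)oct-6-en-1-one | C[C@@H](CC/C=C\C)CC(=O)N1CCCC1 | intermediate
19 | 1-[(S,Z)-3-methylocta-1,6-dien-1-ylidene]pyrrolidin-1-ium triflate (keteniminium salt) | C[C@@H](CC/C=C\C)C=C=[N+]1CCCC1.[O-]S(=O)(=O)C(F)(F)F | intermediate
20 | 1-[cis-fused (4S)-4,7-dimethylbicyclo[3.2.0]heptan-6-ylidene]pyrrolidin-1-ium triflate (4-methyl exo) | C1(=[N+]3CCCC3)[C@@H]2[C@@H](C)CC[C@@H]2C1C.[O-]S(=O)(=O)C(F)(F)F | intermediate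
21 | cis-fused (4S)-4,7-dimethylbicyclo[3.2.0]heptan-6-one (4-methyl exo; epimers at carbon 7) | O=C1[C@@H]2[C@@H](C)CC[C@@H]2C1C | intermediate
22 | lithium enolate of 21 (enolate toward carbon 7) | [Li]OC=1[C@@H]2[C@@H](C)CC[C@@H]2C=1C | intermediate
23 | cis-fused (4S)-4,7-dimethyl-7-vinylbicyclo[3.2.0]heptan-6-one (4-methyl exo; 7-vinyl exo; 7-methyl endo) | O=C1[C@@H]2[C@@H](C)CC[C@@H]2[C@@]1(C)C=C | intermediate
24 | [(4aR,8aS)-4a,7,7-trimethyl-3,4,4a,5,6,7,8,8a-octahydronaphthalen-2-yl]lithium | [Li]C1=C[C@@H]2CC(C)(C)CC[C@@]2(C)CC1 | intermediate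
25 | lithium cyclobutanolate from exo addition of 24 to 23 (octalinyl and vinyl groups cis) | [Li]O[C@]1(C2=C[C@@H]3CC(C)(C)CC[C@@]3(C)CC2)[C@@H]2[C@@H](C)CC[C@@H]2[C@@]1(C)C=C | intermediate
26 | lithium enolate of the ring-expanded tetracyclic ketone (enolate carbon in ring C) | C/C1=C/C[C@@H]2[C@@H]3CC(C)(C)CC[C@@]3(C)CCC2=C(O[Li])[C@@H]2[C@@H](C)CC[C@H]12 | intermediate
27 | tetracyclic ring-B ketone (ring-B/C methine and ring-A/B methine epimeric to the target; ring A/B cis-fused) | C/C1=C/C[C@@H]2[C@@H]3CC(C)(C)CC[C@@]3(C)CC[C@]2(C)C(=O)[C@@H]2[C@@H](C)CC[C@H]12 | intermediate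
28 | tetracyclic ene-dione (27 with a ketone at the ring-B CH2 next to ring C) | C/C1=C/C(=O)[C@@H]2[C@@H]3CC(C)(C)CC[C@@]3(C)CC[C@]2(C)C(=O)[C@@H]2[C@@H](C)CC[C@H]12 | intermediate
29 | dipotassium bis-enolate of the tetracyclic dione (ring-B/C methine equilibrated) | CC1=C2CC[C@H](C)C2=C(O[K])[C@@]2(C)CC[C@]3(C)CCC(C)(C)C[C@H]3[C@@H]2C(O[K])=C1 | intermediate
30 | tetracyclic dione with the target olefin and the target configuration at every stereocentre | C/C1=C2\CC[C@H](C)[C@@H]2C(=O)[C@@]2(C)CC[C@]3(C)CCC(C)(C)C[C@H]3[C@@H]2C(=O)C1 | intermediate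
31 | mono-tosylhydrazone of 30 at the less hindered ketone | C/C1=C2\CC[C@H](C)[C@@H]2C(=O)[C@@]2(C)CC[C@]3(C)CCC(C)(C)C[C@H]3[C@@H]2C(=NNS(=O)(=O)c2ccc(C)cc2)C1 | intermediate
32 | tetracyclic ketone (oxo analogue of the target) | C/C1=C2\CC[C@H](C)[C@@H]2C(=O)[C@@]2(C)CC[C@]3(C)CCC(C)(C)C[C@H]3[C@@H]2CC1 | intermediate
33 | target alcohol CNP0399382.1 | C/C1=C2\CC[C@H](C)[C@@H]2[C@@H](O)[C@@]2(C)CC[C@]3(C)CCC(C)(C)C[C@H]3[C@@H]2CC1 | target

**Step count and risks**

Total steps: 15. Longest linear sequence: 10 steps (steps 1–5 or 6–10, then 11–15).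

Steps most likely to fail:

1. Step 11. The sigmatropic bond must form on the ring-C face syn to the angular methyl, so the alkoxide may instead fragment or undergo a 1,3-shift, and the enolate may be protonated or O-methylated. Fallback, setting out from 12 and 23: the addition is stopped at −78 °C by protonation to give the tertiary cyclobutanol F1. Silylation (Me3SiCl, imidazole) gives the trimethylsilyl ether F2. Heating F2 in toluene effects the neutral siloxy-Cope rearrangement, which has no alkoxide and hence no fragmentation channel, and gives the trimethylsilyl enol ether F3. MeLi in THF then releases enolate 26 regiospecifically, and MeI gives 27, where the route is rejoined.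

2. Step 13. Transannular aldol addition between the two carbonyl groups may occur while only one is enolized, equilibration of the methine may be incomplete, and γ-protonation may return the conjugated enone. Fallback, setting out from 28: DBU in toluene at 60 °C equilibrates only the methine next to the enone carbonyl and gives the trans-fused conjugated ene-dione F4. Irradiation at 350 nm in MeCN with 1,2-dimethylimidazole as proton shuttle effects photochemical deconjugation through the photodienol and gives the β,γ-unsaturated dione F5, still epimeric at the ring-A/B methine. Full double deprotonation with KN(SiMe3)2 at −78 °C gives bis-enolate 29 directly, and inverse quench with AcOH gives 30.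

3. Step 12. Oxidation may occur at the tertiary allylic C–H of ring A or at the allylic methyl, or may over-oxidize. Fallback, setting out from 27: epoxidation of the ring-B olefin with m-CPBA gives the epoxide F6. Opening with PhSeNa (from PhSeSePh and NaBH4 in EtOH) at the less substituted epoxide carbon gives the hydroxy selenide F7. Oxidation with H2O2 and selenoxide syn-elimination, possible only toward the ring-B CH2, gives the tertiary allylic alcohol F8. Oxidative 1,3-transposition with pyridinium chlorochromate (C5H5NH)[CrO3Cl] gives enone 28.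

Further compounds
F1 | step 11 | tertiary cyclobutanol (protonated form of 25) | O[C@]1(C2=C[C@@H]3CC(C)(C)CC[C@@]3(C)CC2)[C@@H]2[C@@H](C)CC[C@@H]2[C@@]1(C)C=C
F2 | step 11 | trimethylsilyl ether of F1 | C[Si](C)(C)O[C@]1(C2=C[C@@H]3CC(C)(C)CC[C@@]3(C)CC2)[C@@H]2[C@@H](C)CC[C@@H]2[C@@]1(C)C=C
F3 | step 11 | trimethylsilyl enol ether of the ring-expanded ketone | C/C1=C/C[C@@H]2[C@@H]3CC(C)(C)CC[C@@]3(C)CCC2=C(O[Si](C)(C)C)[C@@H]2[C@@H](C)CC[C@H]12
F4 | step 13 | trans-fused conjugated ene-dione (28 epimerized at the ring-B/C methine) | C/C1=C/C(=O)[C@H]2[C@@H]3CC(C)(C)CC[C@@]3(C)CC[C@]2(C)C(=O)[C@@H]2[C@@H](C)CC[C@H]12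
F5 | step 13 | deconjugated dione epimeric to 30 at the ring-A/B methine | C/C1=C2\CC[C@H](C)[C@H]2C(=O)[C@@]2(C)CC[C@]3(C)CCC(C)(C)C[C@H]3[C@@H]2C(=O)C1
F6 | step 12 | epoxide of the ring-B olefin of 27 (epoxide configuration not defined) | CC12OC1C[C@@H]3[C@@H]4CC(C)(C)CC[C@@]4(C)CC[C@]3(C)C(=O)[C@@H]3[C@@H](C)CC[C@H]23
F7 | step 12 | hydroxy selenide (tertiary alcohol; phenylselanyl on the adjacent ring-B carbon) | CC1(O)C([Se]c2ccccc2)C[C@@H]2[C@@H]3CC(C)(C)CC[C@@]3(C)CC[C@]2(C)C(=O)[C@@H]2[C@@H](C)CC[C@H]12
F8 | step 12 | tertiary allylic alcohol (olefin shifted toward ring C) | CC1(O)/C=C\[C@@H]2[C@@H]3CC(C)(C)CC[C@@]3(C)CC[C@]2(C)C(=O)[C@@H]2[C@@H](C)CC[C@H]12
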